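**Plan**

- Feature: each benzene ring is a 2,4-dihydroxy-6-alkylbenzoate (C1 carries the ester carbonyl, C2 and C4 the hydroxyls, C6 the side chain). C6, C1 and the ester carbonyl carbon map onto the β-carbon, α-carbon and C=O of an alk-2-ynoate, and C2–C5 with the oxygens at C2 and C4 map onto a 1,3-dioxygenated diene.
- Retrosynthesis: cut ring bonds C1–C2 and C5–C6 of both arenes (four C–C bonds), which turns the two hindered aryl esters into ordinary ynoate esters of an acyclic tetraester. Then cut its three ester C–O bonds, then the alkyne–CH2 bond (epoxide opening), the two dithiane C–C bonds and the alkyne–CO2H bond.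
- Forward: the east hydroxy-ynoate 6 is extended by a silyl-protected hydroxybutanoic acid to alcohol 10, the west ynoic acid 17 comes from a one-flask dithiane linchpin coupling, and esterification gives the acyclic bis-ynoate 18. Both benzene rings then form together in step 13, and ketone, acid and alcohol are unmasked in the last three steps.
- Stereochemistry: all four (R) centres are bought, two with methyl (R)-3-hydroxybutanoate and two with (R)-propylene oxide, which is opened only at its CH2 carbon. No step creates, inverts or enolises a stereocentre.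

Key step: step 13

Remark: lithium acetylides, carboxylates and other conjugate bases formed by simple deprotonation of a numbered compound are treated as forms of that compound and carry no number of their own.
Remark: cycloadduct 21 forms as a mixture of bridgehead diastereomers that converge on aromatisation, so its bridgehead centres are left undefined in the SMILES.

**Route**

Step 1
Reactants: 1 methyl (R)-3-hydroxybutanoate
Product: 2 allyl (R)-3-hydroxybutanoate
Conditions: allyl alcohol (solvent), Bu2SnO (5 mol %), reflux, MeOH distilled off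
Reagents that add atoms: allyl alcohol, C=CCO
Why: Tin-catalysed transesterification in a large excess of allyl alcohol is driven by removal of methanol and does not involve the carbinol stereocentre.

Step 2
Reactants: 2 allyl (R)-3-hydroxybutanoate; 3 propiolic acid
Product: 4 allyl (R)-3-(propioloyloxy)butanoate
Conditions: DCC, DMAP (5 mol %), CH2Cl2, −20 → 0 °C
Reagents that add atoms: none
Why: Steglich esterification of propiolic acid with a secondary alcohol is routine when kept cold with little DMAP, so that the catalyst does not add to the alkynoate, and the stereocentre is only O-acylated.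

Step 3
Reactants: 4 allyl (R)-3-(propioloyloxy)butanoate; 5 (R)-propylene oxide
Product: 6 allyl (R)-3-{[(R)-5-hydroxyhex-2-ynoyl]oxy}butanoate
Conditions: LiHMDS, THF, −78 °C; BF3·OEt2; 5, −78 °C; then H2O
Reagents that add atoms: none
Why: The propiolate C–H is by far the most acidic site, so the amide base should form the lithium alkynide selectively at −78 °C, and BF3-assisted SN2 opening of the epoxide at its CH2 terminus (Yamaguchi–Hirao alkynylation) gives the homopropargylic alcohol with the (R) centre of 5 untouched.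

Step 4
Reactants: 1 methyl (R)-3-hydroxybutanoate
Product: 7 methyl (R)-3-(tert-butyldimethylsilyloxy)butanoate
Conditions: TBSCl, imidazole, DMF, rt
Reagents that add atoms: tert-butyldimethylsilyl chloride, CC(C)(C)[Si](C)(C)Cl
Why: Imidazole-promoted silylation of a secondary alcohol is standard and leaves the configuration unchanged.

Step 5
Reactants: 7 methyl (R)-3-(tert-butyldimethylsilyloxy)butanoate
Product: 8 (R)-3-(tert-butyldimethylsilyloxy)butanoic acid
Conditions: LiOH, THF/MeOH/H2O, 0 °C → rt; cold 1 M HCl to pH 3–4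
Reagents that add atoms: lithium hydroxide, [Li+].[OH-]
Why: Saponification of the methyl ester proceeds without β-elimination because a silyloxy group is a poor leaving group, and the TBS ether survives the brief cold acidification.

Step 6
Reactants: 6 allyl (R)-3-{[(R)-5-hydroxyhex-2-ynoyl]oxy}butanoate; 8 (R)-3-(tert-butyldimethylsilyloxy)butanoic acid
Product: 9 allyl (R)-3-{[(R)-5-{[(R)-3-(tert-butyldimethylsilyloxy)butanoyl]oxy}hex-2-ynoyl]oxy}butanoate
Conditions: DCC, DMAP (10 mol %), CH2Cl2, 0 °C → rt
Reagents that add atoms: none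
Why: Steglich esterification of the homopropargylic alcohol works here because the activated acid carries only a silyloxy group at its β-position and so cannot eliminate, while catalytic DMAP is too weak a base to harm the 3-acyloxybutanoate already present.

Step 7
Reactants: 9 silyl ether of the east diester
Product: 10 allyl (R)-3-{[(R)-5-{[(R)-3-hydroxybutanoyl]oxy}hex-2-ynoyl]oxy}butanoate
Conditions: HF·pyridine, pyridine, THF, 0 °C → rt
Reagents that add atoms: none
Why: Buffered HF cleaves the secondary TBS ether under mildly acidic conditions that leave the ynoate, the allyl ester and the base-sensitive β-acyloxy esters alone.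

Step 8
Reactants: 11 2-(tert-butyldimethylsilyl)-1,3-dithiane; 5 (R)-propylene oxide; 12 3-bromo-1-(trimethylsilyl)prop-1-yne
Product: 15 2-[(R)-2-(tert-butyldimethylsilyloxy)propyl]-2-[3-(trimethylsilyl)prop-2-yn-1-yl]-1,3-dithiane, via lithium alkoxide adduct 13 (not isolated), via Brook-rearranged 2-lithiodithiane 14 (not isolated)
Conditions: t-BuLi, Et2O, −78 → −45 °C; 5, −78 → −25 °C; then 12, HMPA/THF, −78 → 0 °C
Reagents that add atoms: none
Why: In this three-component dithiane linchpin coupling (Corey–Seebach umpolung with anion relay) the lithiated silyl dithiane opens the epoxide at CH2, HMPA then triggers a 1,4-Brook rearrangement that protects the new alkoxide as its TBS ether and regenerates a dithiane anion, and this anion is alkylated by the silyl-capped propargylic bromide, with the (R) centre of 5 never at the reacting carbon.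

Step 9
Reactants: 15 bis-alkylated dithiane with C-silyl alkyne
Product: 16 2-[(R)-2-(tert-butyldimethylsilyloxy)propyl]-2-(prop-2-yn-1-yl)-1,3-dithiane
Conditions: K2CO3 (cat.), MeOH, rt
Reagents that add atoms: none
Why: Base-catalysed methanolysis removes the alkynyl trimethylsilyl group selectively, since the secondary TBS ether and the dithiane are inert to carbonate in methanol.

Step 10
Reactants: 16 terminal alkyne dithiane
Product: 17 4-{2-[(R)-2-(tert-butyldimethylsilyloxy)propyl]-1,3-dithian-2-yl}but-2-ynoic acid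
Conditions: n-BuLi, THF, −78 °C; CO2 (g), −78 → 0 °C; cold 1 M HCl to pH 3
Reagents that add atoms: carbon dioxide, O=C=O
Why: The terminal alkyne is the only acidic C–H (the dithiane carbon is quaternary), and carboxylation of the lithium acetylide with CO2 is a standard route to alk-2-ynoic acids.

Step 11
Reactants: 10 east hydroxy diester ynoate; 17 west ynoic acid
Product: 18 allyl (R)-3-{[(R)-5-{[(R)-3-({4-[2-((R)-2-(tert-butyldimethylsilyloxy)propyl)-1,3-dithian-2-yl]but-2-ynoyl}oxy)butanoyl]oxy}hex-2-ynoyl]oxy}butanoate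
Conditions: DCC, DMAP (5 mol %), CH2Cl2, −20 → 0 °C
Reagents that add atoms: none
Why: Steglich esterification of an unhindered alk-2-ynoic acid with the secondary alcohol installs the future aryl ester before the arene exists, and the cold, weakly basic conditions avoid both ynoate-to-allenoate isomerisation and elimination of the β-acyloxy esters.

Step 12
Reactants: 19 dimedone
Product: 20 5,5-dimethyl-1,3-bis(trimethylsilyloxy)cyclohexa-1,3-diene
Conditions: TMSOTf (2.2 equiv), Et3N, Et2O, 0 °C → rt; distillation
Reagents that add atoms: trimethylsilyl trifluoromethanesulfonate, C[Si](C)(C)OS(=O)(=O)C(F)(F)F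
Why: Twofold O-silylation of a cyclic 1,3-diketone with silyl triflate and amine passes through a symmetric 1,3-bis(silyloxy)allyl cation whose deprotonation at either flanking CH2 gives the same diene.

Step 13
Reactants: 18 linear bis(alk-2-ynoate) tetraester; 20 5,5-dimethyl-1,3-bis(trimethylsilyloxy)cyclohexa-1,3-diene (two equivalents consumed)
Product: 23 allyl (R)-3-[(2,4-dihydroxy-6-{(R)-2-[((R)-3-{[2,4-dihydroxy-6-({2-[(R)-2-(tert-butyldimethylsilyloxy)propyl]-1,3-dithian-2-yl}methyl)benzoyl]oxy}butanoyl)oxy]propyl}benzoyl)oxy]butanoate, via bis(bicyclooctadiene) cycloadduct 21 (not isolated), via tetrakis(trimethylsilyl) ether 22 (not isolated)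
Conditions: 20 (excess), neat, sealed tube, 150 °C; excess 20 removed in vacuo; MeOH, silica gel, rt
Reagents that add atoms: none
Why: Each alk-2-ynoate is a polarised 2π partner with its largest LUMO coefficient at the β-carbon, and the s-cis-locked bis(silyloxy)diene has its largest HOMO coefficient at the unsubstituted terminus, so an asynchronous but concerted intermolecular [4+2] cycloaddition joins that terminus to the β-carbon (arene bond C5–C6) and the silyloxy-bearing terminus to the α-carbon (arene bond C1–C2), closing each new six-membered ring as a bicyclo[2.2.2]octa-2,5-diene in 21. A retro-[4+2] then expels the CMe2–CH2 bridge as 2-methylpropene, which makes the sequence irreversible and leaves the tetrasilyl ether 22, whose aryl silyl ethers are methanolysed on work-up while the secondary TBS ether stays. The closest known reaction type is the Alder–Rickert benzannulation of alkynoate esters with 1,3-bis(silyloxy)cyclohexa-1,3-dienes to resorcylates, applied here to two insulated and electronically alike ynoates of one molecule. No lasting stereocentre is formed, because the bridgehead centres of 21 vanish on aromatisation, and the four existing centres are remote and cannot epimerise under neutral heating. The selectivity needed is regiochemical (hydroxyls at C2 and C4, chain at C6) and is secured by the matched donor–acceptor polarisation just described, while chemoselectivity follows from the absence of any other activated π-system and of any base that could eliminate the 3-acyloxybutanoates.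

Step 14
Reactants: 23 bis-resorcylate dithiane
Product: 24 allyl (R)-3-[(2,4-dihydroxy-6-{(R)-2-[((R)-3-{[2,4-dihydroxy-6-((R)-4-(tert-butyldimethylsilyloxy)-2-oxopentyl)benzoyl]oxy}butanoyl)oxy]propyl}benzoyl)oxy]butanoate
Conditions: MeI (excess), CaCO3, MeCN/H2O (9:1), 40 °C, dark
Reagents that add atoms: water, O
Why: Alkylative dithiane hydrolysis (S-methylation to a sulfonium leaving group, then water capture of the thionium ion) is non-oxidising and therefore suited to the electron-rich resorcinols, while the insoluble carbonate only buffers the hydrogen iodide and is too weak a base to cause phenol methylation or β-elimination.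

Step 15
Reactants: 24 keto bis-resorcylate allyl ester
Product: 25 (R)-3-[(2,4-dihydroxy-6-{(R)-2-[((R)-3-{[2,4-dihydroxy-6-((R)-4-(tert-butyldimethylsilyloxy)-2-oxopentyl)benzoyl]oxy}butanoyl)oxy]propyl}benzoyl)oxy]butanoic acid
Conditions: Pd(PPh3)4 (5 mol %), N-methylaniline, THF, rt
Reagents that add atoms: none
Why: Tsuji–Trost deallylation ionises only the allyl ester to a π-allylpalladium carboxylate, and the weakly basic aniline traps the allyl unit without forming phenolates or inducing elimination in the acyloxybutanoates or the β-silyloxy ketone.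

Step 16
Reactants: 25 silyl-protected seco acid
Product: 26 Hansforester I
Conditions: HF·pyridine, pyridine, THF, 0 °C → rt; TMSOMe quench, evaporation, reversed-phase chromatography
Reagents that add atoms: none
Why: Buffered HF removes the last silyl ether under mildly acidic conditions that avoid dehydration or retro-aldol cleavage of the β-hydroxy ketone and acyl migration or elimination in the polyester, and the methoxysilane quench leaves only volatile by-products.

**Compound list**

1 | methyl (R)-3-hydroxybutanoate | O[C@H](C)CC(=O)OC | starting material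
2 | allyl (R)-3-hydroxybutanoate | O[C@H](C)CC(=O)OCC=C | intermediate
3 | propiolic acid | C#CC(=O)O | starting material
4 | allyl (R)-3-(propioloyloxy)butanoate | C#CC(=O)O[C@H](C)CC(=O)OCC=C | intermediate
5 | (R)-propylene oxide | C[C@@H]1CO1 | starting material
6 | allyl (R)-3-{[(R)-5-hydroxyhex-2-ynoyl]oxy}butanoate | C[C@H](CC#CC(=O)O[C@H](C)CC(=O)OCC=C)O | intermediate
7 | methyl (R)-3-(tert-butyldimethylsilyloxy)butanoate | C[C@H](CC(=O)OC)O[Si](C)(C)C(C)(C)C | intermediate
8 | (R)-3-(tert-butyldimethylsilyloxy)butanoic acid | C[C@H](CC(=O)O)O[Si](C)(C)C(C)(C)C | intermediate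
9 | allyl (R)-3-{[(R)-5-{[(R)-3-(tert-butyldimethylsilyloxy)butanoyl]oxy}hex-2-ynoyl]oxy}butanoate | C[C@H](CC#CC(=O)O[C@H](C)CC(=O)OCC=C)OC(=O)C[C@@H](C)O[Si](C)(C)C(C)(C)C | intermediate
10 | allyl (R)-3-{[(R)-5-{[(R)-3-hydroxybutanoyl]oxy}hex-2-ynoyl]oxy}butanoate | C[C@H](CC#CC(=O)O[C@H](C)CC(=O)OCC=C)OC(=O)C[C@@H](C)O | intermediate
11 | 2-(tert-butyldimethylsilyl)-1,3-dithiane | CC(C)(C)[Si](C)(C)C1SCCCS1 | starting material
12 | 3-bromo-1-(trimethylsilyl)prop-1-yne | C[Si](C)(C)C#CCBr | starting material
13 | lithium (R)-1-[2-(tert-butyldimethylsilyl)-1,3-dithian-2-yl]propan-2-olate (not isolated) | [Li+].C[C@@H]([O-])CC1([Si](C)(C)C(C)(C)C)SCCCS1 | intermediate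
14 | 2-lithio-2-[(R)-2-(tert-butyldimethylsilyloxy)propyl]-1,3-dithiane (not isolated) | [Li]C1(C[C@@H](C)O[Si](C)(C)C(C)(C)C)SCCCS1 | intermediate
15 | 2-[(R)-2-(tert-butyldimethylsilyloxy)propyl]-2-[3-(trimethylsilyl)prop-2-yn-1-yl]-1,3-dithiane | C[C@H](CC1(CC#C[Si](C)(C)C)SCCCS1)O[Si](C)(C)C(C)(C)C | intermediate
16 | 2-[(R)-2-(tert-butyldimethylsilyloxy)propyl]-2-(prop-2-yn-1-yl)-1,3-dithiane | C[C@H](CC1(CC#C)SCCCS1)O[Si](C)(C)C(C)(C)C | intermediate
17 | 4-{2-[(R)-2-(tert-butyldimethylsilyloxy)propyl]-1,3-dithian-2-yl}but-2-ynoic acid | C[C@H](CC1(CC#CC(=O)O)SCCCS1)O[Si](C)(C)C(C)(C)C | intermediate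
18 | allyl (R)-3-{[(R)-5-{[(R)-3-({4-[2-((R)-2-(tert-butyldimethylsilyloxy)propyl)-1,3-dithian-2-yl]but-2-ynoyl}oxy)butanoyl]oxy}hex-2-ynoyl]oxy}butanoate (linear bis(alk-2-ynoate) tetraester) | C[C@H](CC#CC(=O)O[C@H](C)CC(=O)OCC=C)OC(=O)C[C@@H](C)OC(=O)C#CCC1(C[C@@H](C)O[Si](C)(C)C(C)(C)C)SCCCS1 | intermediate
19 | dimedone (5,5-dimethylcyclohexane-1,3-dione) | CC1(C)CC(=O)CC(=O)C1 | starting material
20 | 5,5-dimethyl-1,3-bis(trimethylsilyloxy)cyclohexa-1,3-diene | CC1(C)CC(O[Si](C)(C)C)=CC(O[Si](C)(C)C)=C1 | intermediate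
21 | twofold bicyclo[2.2.2]octa-2,5-diene cycloadduct of 18 with 20, bridgehead diastereomer mixture (not isolated) | C[C@H](CC1=C(C(=O)O[C@H](C)CC(=O)OCC=C)C2(O[Si](C)(C)C)CC(C)(C)C1C(O[Si](C)(C)C)=C2)OC(=O)C[C@@H](C)OC(=O)C1=C(CC3(C[C@@H](C)O[Si](C)(C)C(C)(C)C)SCCCS3)C2C(O[Si](C)(C)C)=CC1(O[Si](C)(C)C)CC2(C)C | intermediate
22 | tetrakis(trimethylsilyl) aryl ether of 23 (not isolated) | C[C@H](Cc1cc(O[Si](C)(C)C)cc(O[Si](C)(C)C)c1C(=O)O[C@H](C)CC(=O)OCC=C)OC(=O)C[C@@H](C)OC(=O)c1c(O[Si](C)(C)C)cc(O[Si](C)(C)C)cc1CC1(C[C@@H](C)O[Si](C)(C)C(C)(C)C)SCCCS1 | intermediate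
23 | allyl (R)-3-[(2,4-dihydroxy-6-{(R)-2-[((R)-3-{[2,4-dihydroxy-6-({2-[(R)-2-(tert-butyldimethylsilyloxy)propyl]-1,3-dithian-2-yl}methyl)benzoyl]oxy}butanoyl)oxy]propyl}benzoyl)oxy]butanoate | C[C@H](Cc1cc(O)cc(O)c1C(=O)O[C@H](C)CC(=O)OCC=C)OC(=O)C[C@@H](C)OC(=O)c1c(O)cc(O)cc1CC1(C[C@@H](C)O[Si](C)(C)C(C)(C)C)SCCCS1 | intermediate
24 | allyl (R)-3-[(2,4-dihydroxy-6-{(R)-2-[((R)-3-{[2,4-dihydroxy-6-((R)-4-(tert-butyldimethylsilyloxy)-2-oxopentyl)benzoyl]oxy}butanoyl)oxy]propyl}benzoyl)oxy]butanoate | C[C@H](Cc1cc(O)cc(O)c1C(=O)O[C@H](C)CC(=O)OCC=C)OC(=O)C[C@@H](C)OC(=O)c1c(O)cc(O)cc1CC(=O)C[C@@H](C)O[Si](C)(C)C(C)(C)C | intermediate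
25 | (R)-3-[(2,4-dihydroxy-6-{(R)-2-[((R)-3-{[2,4-dihydroxy-6-((R)-4-(tert-butyldimethylsilyloxy)-2-oxopentyl)benzoyl]oxy}butanoyl)oxy]propyl}benzoyl)oxy]butanoic acid | C[C@H](Cc1cc(O)cc(O)c1C(=O)O[C@H](C)CC(=O)O)OC(=O)C[C@@H](C)OC(=O)c1c(O)cc(O)cc1CC(=O)C[C@@H](C)O[Si](C)(C)C(C)(C)C | intermediate
26 | Hansforester I, (R)-3-[(2,4-dihydroxy-6-{(R)-2-[((R)-3-{[2,4-dihydroxy-6-((R)-4-hydroxy-2-oxopentyl)benzoyl]oxy}butanoyl)oxy]propyl}benzoyl)oxy]butanoic acid | C[C@H](Cc1cc(O)cc(O)c1C(=O)O[C@H](C)CC(=O)O)OC(=O)C[C@@H](C)OC(=O)c1c(O)cc(O)cc1CC(=O)C[C@@H](C)O | target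

**Step count**

Total: 16 steps.
Longest linear sequence: 10 steps (1 → 2 → 4 → 6 → 9 → 10 → 18 → 23 → 24 → 25 → 26; steps 1, 2, 3, 6, 7, 11, 13, 14, 15, 16).

**Steps most likely to fail**

Step 13. The second cycloaddition may stall, because the CMe2 carbon of 20 lies next to the diene terminus that must bond to the neopentyl-like β-carbon of the dithiane-bearing ynoate, and the prolonged heating then needed may degrade the polyester. The fallback sets out again from 18 and uses a diene without that quaternary carbon. Cyclohexane-1,3-dione F1 would be bis-silylated (TMSOTf, Et3N, Et2O) to 1,3-bis(trimethylsilyloxy)cyclohexa-1,3-diene F2. Heating 18 with F2 should give the ethano-bridged bis-cycloadduct F3, which aromatises by Alder–Rickert loss of ethene instead of 2-methylpropene when the temperature is raised to about 180–200 °C in o-dichlorobenzene. This gives the same tetrasilyl ether 22, and methanolysis rejoins the route at 23.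

Step 14. The large excess of methyl iodide may O-methylate the free phenols, or hydrolysis of the hindered dithiane may remain incomplete under conditions mild enough for the resorcinols. The fallback starts from 23 and caps the four phenols first (Ac2O, pyridine, cat. DMAP, 0 °C) to give the tetraacetate F4. The now electron-poor arenes should tolerate an oxidative dethioketalisation (PhI(OCOCF3)2, MeCN/H2O, 0 °C) to the ketone tetraacetate F5. The aryl acetates, far more labile than the alkyl esters, would then be removed by brief methanolysis (NaHCO3, MeOH, 0 °C), which returns to 24.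

Step 3. The lithiated propiolate carries two further ester groups, so proton transfer from their α-positions or Claisen-type self-condensation may outrun the epoxide opening. The fallback starts from 5 and introduces alkyne and carboxyl separately. Lithium acetylide–ethylenediamine complex in DMSO opens 5 to (R)-pent-4-yn-2-ol F6, and silylation (TBSCl, imidazole) gives (R)-tert-butyldimethyl(pent-4-yn-2-yloxy)silane F7. Treatment with n-BuLi and then CO2 gives (R)-5-(tert-butyldimethylsilyloxy)hex-2-ynoic acid F8. Steglich esterification with 2 gives allyl (R)-3-{[(R)-5-(tert-butyldimethylsilyloxy)hex-2-ynoyl]oxy}butanoate F9, and HF·pyridine returns to 6. Compounds 3 and 4 are then not needed.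

**Further compounds**

F1 | step 13 | cyclohexane-1,3-dione | O=C1CC(=O)CCC1
F2 | step 13 | 1,3-bis(trimethylsilyloxy)cyclohexa-1,3-diene | C[Si](C)(C)OC1=CC(O[Si](C)(C)C)=CCC1
F3 | step 13 | ethano-bridged bis-cycloadduct of 18 with F2 (bridgehead diastereomer mixture) | C[C@H](CC1=C(C(=O)O[C@H](C)CC(=O)OCC=C)C2(O[Si](C)(C)C)CCC1C(O[Si](C)(C)C)=C2)OC(=O)C[C@@H](C)OC(=O)C1=C(CC3(C[C@@H](C)O[Si](C)(C)C(C)(C)C)SCCCS3)C2C(O[Si](C)(C)C)=CC1(O[Si](C)(C)C)CC2
F4 | step 14 | tetraacetate of 23 | C[C@H](Cc1cc(OC(C)=O)cc(OC(C)=O)c1C(=O)O[C@H](C)CC(=O)OCC=C)OC(=O)C[C@@H](C)OC(=O)c1c(OC(C)=O)cc(OC(C)=O)cc1CC1(C[C@@H](C)O[Si](C)(C)C(C)(C)C)SCCCS1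
F5 | step 14 | tetraacetate of 24 | C[C@H](Cc1cc(OC(C)=O)cc(OC(C)=O)c1C(=O)O[C@H](C)CC(=O)OCC=C)OC(=O)C[C@@H](C)OC(=O)c1c(OC(C)=O)cc(OC(C)=O)cc1CC(=O)C[C@@H](C)O[Si](C)(C)C(C)(C)C
F6 | step 3 | (R)-pent-4-yn-2-ol | C[C@@H](O)CC#C
F7 | step 3 | (R)-tert-butyldimethyl(pent-4-yn-2-yloxy)silane | C[C@H](CC#C)O[Si](C)(C)C(C)(C)C
F8 | step 3 | (R)-5-(tert-butyldimethylsilyloxy)hex-2-ynoic acid | C[C@H](CC#CC(=O)O)O[Si](C)(C)C(C)(C)C
F9 | step 3 | allyl (R)-3-{[(R)-5-(tert-butyldimethylsilyloxy)hex-2-ynoyl]oxy}butanoate | C[C@H](CC#CC(=O)O[C@H](C)CC(=O)OCC=C)O[Si](C)(C)C(C)(C)C
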